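**Retrosynthetic overview**

- End game: the target comes from quercetin 3-acetate by sulfation of O7, O3' and O4' (the chelated 5-OH stays free). Quercetin 3-acetate comes from its 5,7,3',4'-tetrabenzyl ether by hydrogenolysis, and that from a 3-O-(1-adamantyl) flavonol by acidolysis and acetylation of the single 3-OH.
- Feature the strategy rests on: in flavone numbering, C2 (carrying ring B) and C3 (carrying O3) of ring C are the two sp carbons of an aryl ynol ether Ar-C≡C-OR. O1, ring A and C4 together are a 2-hydroxybenzaldehyde that only has to give up its formyl hydrogen.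
- Key disconnection: C3-C4 and O1-C2, made in one rhodium-catalysed oxidative formyl C-H annulation of the salicylaldehyde with the ynol ether. R is 1-adamantyl, which cannot undergo retro-ene loss but is acid-labile.
- Precursors: the salicylaldehyde by magnesium-mediated ortho-formylation of 3,5-bis(benzyloxy)phenol; the ynol ether from 1-adamantanol, trichloroethylene and 4-bromo-1,2-bis(benzyloxy)benzene (dichlorovinyl ether, alkoxyacetylide, Negishi coupling).
- Ring order: rings A and B are bought as benzene rings; ring C is the only ring formed, in the key step.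

Key step: step 4

Assumption 1: compounds 1, 4, 5 and 8 are taken as purchasable.
Assumption 2: the target is drawn as the free tris(hydrogen sulfate). Aryl hydrogen sulfates are handled as salts, so step 8 passes through the pyridinium salt and the acid form is set free by cold cation exchange directly before use.

**Step 1**
Reactants: 1 3,5-bis(benzyloxy)phenol
Product: 3 2,4-bis(benzyloxy)-6-hydroxybenzaldehyde, via hydroxymethylphenol 2 (not isolated)
Conditions: MgCl2 (1.5 equiv), Et3N (3.8 equiv), paraformaldehyde (6 equiv), MeCN, reflux; then 1 M HCl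
Reagents that add atoms: formaldehyde (as paraformaldehyde), C=O
Why: Casnati–Skattebøl ortho-formylation, in which the magnesium phenoxide delivers formaldehyde to the ortho carbon through a chelate and a second formaldehyde oxidises the benzylic alkoxide by hydride transfer; the two ortho positions of 1 are equivalent, so a single aldehyde should result.

**Step 2**
Reactants: 4 1-adamantanol; 5 trichloroethylene
Product: 7 (E)-1-[(1,2-dichloroethenyl)oxy]adamantane, via dichloroacetylene 6 (not isolated)
Conditions: KH (1.2 equiv), THF, 0 °C → rt; then 5 (1.1 equiv), −50 °C → rt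
Reagents that add atoms: none
Why: Greene dichlorovinyl ether synthesis, in which the potassium alkoxide eliminates HCl from 5 and then adds anti to the dichloroacetylene so formed, which fixes the E geometry.

**Step 3**
Reactants: 7 (E)-1-[(1,2-dichloroethenyl)oxy]adamantane; 8 4-bromo-1,2-bis(benzyloxy)benzene
Product: 12 1-{[3,4-bis(benzyloxy)phenyl]ethynyloxy}adamantane, via chloroalkynyl ether 9 (not isolated), via lithium alkoxyacetylide 10 (not isolated), via alkynylzinc chloride 11 (not isolated)
Conditions: n-BuLi (2.2 equiv), THF, −78 → −40 °C; ZnCl2 (1.2 equiv), −40 → 0 °C; 8 (0.8 equiv), Pd2(dba)3 (2 mol%), XPhos (8 mol%), THF, rt → 45 °C; chromatography on Et3N-deactivated silica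
Reagents that add atoms: none
Why: n-BuLi removes the vinyl hydrogen, LiCl is lost and chlorine–lithium exchange on the chloroalkyne gives the lithium alkoxyacetylide, which after transmetalation to zinc undergoes Negishi coupling with the aryl bromide at zerovalent palladium under non-acidic conditions that the ynol ether tolerates.

**Step 4**
Reactants: 3 2,4-bis(benzyloxy)-6-hydroxybenzaldehyde; 12 1-{[3,4-bis(benzyloxy)phenyl]ethynyloxy}adamantane
Product: 13 3-(1-adamantyloxy)-5,7-bis(benzyloxy)-2-[3,4-bis(benzyloxy)phenyl]-4H-chromen-4-one (3-O-(1-adamantyl)-5,7,3',4'-tetra-O-benzylquercetin)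
Conditions: [Cp*RhCl2]2 (2.5 mol%), anhydrous Cu(OAc)2 (2.2 equiv), Na2CO3 (2.5 equiv), 4 Å MS, toluene, 80 °C, Ar; 12 (1.5 equiv) added over 4 h
Reagents that add atoms: none
Why: Proposed new method: the phenoxide of 3 binds trivalent rhodium (Cp*Rh acetate formed from [Cp*RhCl2]2 and Cu(OAc)2) and acetate-assisted metalation cleaves the formyl C-H bond to a five-membered acylrhodacycle; ynol ether 12 then inserts into the Rh-acyl bond to give a seven-membered oxarhodacycle, C-O reductive elimination releases 13 and monovalent rhodium, and Cu(OAc)2 restores trivalent rhodium. The closest known reaction type is the rhodium-catalysed oxidative annulation of salicylaldehydes with diaryl and aryl alkyl alkynes to 2,3-disubstituted chromones; an ynol ether has not been used as the alkyne partner, hence the label. Ring C is closed as a (4+2) annulation, C3-C4 by migratory insertion and O1-C2 by C-O reductive elimination from the seven-membered metallacycle. No stereocenter is formed. The step needs the acyl carbon to bond to the oxygen-bearing alkyne carbon: the ynol ether is polarised with its electrophilic carbon next to oxygen, so the migrating acyl group should go there, and rhodium should take the aryl-bearing, more nucleophilic carbon as it does with aryl alkyl alkynes, so both effects point the same way. Na2CO3 and molecular sieves are there to keep the AcOH by-product and water from adding to the ynol ether, and the 1-adamantyl group excludes retro-ene loss of an alkene at 80 °C because that would need a bridgehead double bond.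

**Step 5**
Reactants: 13 3-O-(1-adamantyl)-5,7,3',4'-tetra-O-benzylquercetin
Product: 14 5,7-bis(benzyloxy)-2-[3,4-bis(benzyloxy)phenyl]-3-hydroxy-4H-chromen-4-one (5,7,3',4'-tetra-O-benzylquercetin)
Conditions: TFA/CH2Cl2 (1:2), 1,3-dimethoxybenzene (5 equiv), 0 °C → rt, monitored; aq. NaHCO3
Reagents that add atoms: none
Why: SN1 acidolysis of a tertiary alkyl ether, in which protonation makes the flavonol a good leaving group and the 1-adamantyl cation is trapped by Friedel–Crafts alkylation of 1,3-dimethoxybenzene, while the primary benzyl aryl ethers should ionise far more slowly at this temperature.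

**Step 6**
Reactants: 14 5,7,3',4'-tetra-O-benzylquercetin
Product: 15 5,7-bis(benzyloxy)-2-[3,4-bis(benzyloxy)phenyl]-4-oxo-4H-chromen-3-yl acetate (3-O-acetyl-5,7,3',4'-tetra-O-benzylquercetin)
Conditions: Ac2O (1.5 equiv), pyridine, DMAP (5 mol%), CH2Cl2, 0 °C → rt
Reagents that add atoms: acetic anhydride, CC(=O)OC(C)=O
Why: DMAP-catalysed O-acylation of the only free hydroxyl group in the molecule.

**Step 7**
Reactants: 15 3-O-acetyl-5,7,3',4'-tetra-O-benzylquercetin
Product: 16 2-(3,4-dihydroxyphenyl)-5,7-dihydroxy-4-oxo-4H-chromen-3-yl acetate (quercetin 3-acetate)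
Conditions: H2 (1 atm), 10% Pd/C, THF/EtOAc (1:1), rt
Reagents that add atoms: none
Why: hydrogenolysis of the four benzyl aryl ethers on Pd/C in a non-nucleophilic solvent, conditions under which the chromone C2-C3 double bond and the 3-acetate should stay intact.

**Step 8**
Reactants: 16 quercetin 3-acetate
Product: 17 target
Conditions: SO3·pyridine (15 equiv), dry DMF/pyridine (4:1), rt → 40 °C; then Dowex 50W (H+ form), H2O, 0 °C; C18 chromatography
Reagents that add atoms: sulfur trioxide–pyridine complex, O=S(=O)([O-])[n+]1ccccc1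
Why: O-sulfation of phenols with an amine–SO3 complex, in which 5-OH is held in a six-membered hydrogen bond to the C4 carbonyl and is the least nucleophilic hydroxyl group, so O7, O3' and O4' should react and O5 should not.

**Compound list**

1 | 3,5-bis(benzyloxy)phenol | Oc1cc(OCc2ccccc2)cc(OCc2ccccc2)c1 | starting material
2 | 3,5-bis(benzyloxy)-2-(hydroxymethyl)phenol (magnesium salt in the flask, not isolated) | OCc1c(O)cc(OCc2ccccc2)cc1OCc1ccccc1 | intermediate
3 | 2,4-bis(benzyloxy)-6-hydroxybenzaldehyde | O=Cc1c(O)cc(OCc2ccccc2)cc1OCc1ccccc1 | intermediate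
4 | 1-adamantanol | OC12CC3CC(CC(C3)C1)C2 | starting material
5 | trichloroethylene | ClC=C(Cl)Cl | starting material
6 | dichloroacetylene (not isolated) | ClC#CCl | intermediate
7 | (E)-1-[(1,2-dichloroethenyl)oxy]adamantane | Cl/C=C(/Cl)OC12CC3CC(CC(C3)C1)C2 | intermediate
8 | 4-bromo-1,2-bis(benzyloxy)benzene | Brc1ccc(OCc2ccccc2)c(OCc2ccccc2)c1 | starting material
9 | 1-[(chloroethynyl)oxy]adamantane (not isolated) | ClC#COC12CC3CC(CC(C3)C1)C2 | intermediate
10 | lithium (1-adamantyloxy)ethynide (not isolated) | [Li]C#COC12CC3CC(CC(C3)C1)C2 | intermediate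
11 | chloro[(1-adamantyloxy)ethynyl]zinc (not isolated) | Cl[Zn]C#COC12CC3CC(CC(C3)C1)C2 | intermediate
12 | 1-{[3,4-bis(benzyloxy)phenyl]ethynyloxy}adamantane | C(#Cc1ccc(OCc2ccccc2)c(OCc2ccccc2)c1)OC12CC3CC(CC(C3)C1)C2 | intermediate
13 | 3-O-(1-adamantyl)-5,7,3',4'-tetra-O-benzylquercetin | O=c1c(OC23CC4CC(CC(C4)C2)C3)c(-c2ccc(OCc3ccccc3)c(OCc3ccccc3)c2)oc2cc(OCc3ccccc3)cc(OCc3ccccc3)c12 | intermediate
14 | 5,7,3',4'-tetra-O-benzylquercetin | O=c1c(O)c(-c2ccc(OCc3ccccc3)c(OCc3ccccc3)c2)oc2cc(OCc3ccccc3)cc(OCc3ccccc3)c12 | intermediate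
15 | 3-O-acetyl-5,7,3',4'-tetra-O-benzylquercetin | CC(=O)Oc1c(-c2ccc(OCc3ccccc3)c(OCc3ccccc3)c2)oc2cc(OCc3ccccc3)cc(OCc3ccccc3)c2c1=O | intermediate
16 | quercetin 3-acetate | CC(=O)Oc1c(-c2ccc(O)c(O)c2)oc2cc(O)cc(O)c2c1=O | intermediate
17 | target | CC(=O)Oc1c(-c2ccc(OS(=O)(=O)O)c(OS(=O)(=O)O)c2)oc2cc(OS(=O)(=O)O)cc(O)c2c1=O | target

**Step count**

Total: 8 steps. Longest linear sequence: 7 steps (steps 2 to 8, from 1-adamantanol and trichloroethylene).

**Steps most likely to fail**

1. Step 4 (Proposed new method). The ynol ether may be consumed by addition of AcOH, water or the phenol before it inserts. Insertion may occur with the reverse orientation. The acylrhodium may decarbonylate and lead to a benzofuran.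
Fallback by known chemistry, setting out from 8 and 3 and coming back at 14: Sonogashira coupling of 8 with ethynyltrimethylsilane (Pd(PPh3)2Cl2, CuI, Et3N, 70 °C) should give {[3,4-bis(benzyloxy)phenyl]ethynyl}trimethylsilane F1. K2CO3 in MeOH then gives 1,2-bis(benzyloxy)-4-ethynylbenzene F2. Its magnesium acetylide (EtMgBr, THF; 2.5 equiv, one equivalent being used up by the phenol) adds to aldehyde 3 to give racemic 1-[2,4-bis(benzyloxy)-6-hydroxyphenyl]-3-[3,4-bis(benzyloxy)phenyl]prop-2-yn-1-ol F3. MnO2 in CH2Cl2 oxidises this to the ynone 1-[2,4-bis(benzyloxy)-6-hydroxyphenyl]-3-[3,4-bis(benzyloxy)phenyl]prop-2-yn-1-one F4. DMAP (10 mol%) in DMF closes ring C by 6-endo-dig oxa-Michael addition to 5,7,3',4'-tetra-O-benzylluteolin F5. Dimethyldioxirane in acetone/CH2Cl2 at 0 °C epoxidises C2-C3 to the racemic cis-fused flavone 2,3-oxide F6, and a trace of p-TsOH opens it to flavonol 14.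

2. Step 5. Ionisation of the adamantyl ether may be slow, and on longer exposure the peri 5-O-benzyl ether may be lost or ring A may be C-alkylated.
Fallback, setting out from 13 and coming back at 16: BCl3 (2.5 equiv, CH2Cl2, −78 °C) uses chelation to the C4 carbonyl to cleave both flanking ethers on purpose, the 3-O-adamantyl and the 5-O-benzyl, leaving the three remote benzyl ethers and giving 7,3',4'-tri-O-benzylquercetin F7. Ac2O (1.05 equiv) in pyridine at 0 °C acetylates the 3-OH in preference to the strongly chelated 5-OH and gives 3-O-acetyl-7,3',4'-tri-O-benzylquercetin F8. Hydrogenolysis (H2, Pd/C, THF/EtOAc) then gives 16, so that 14 and 15 are bypassed.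

3. Step 8. Sulfation may stop short at the crowded 3',4'-catechol, the 3-acetyl group may be lost or transferred in the basic medium, and aryl sulfates may hydrolyse while in the acid form.
Fallback, setting out from 16 and coming back at 17: 2,2,2-trichloroethyl chlorosulfate (3.6 equiv, Et3N, DMAP, THF, 0 °C) converts the three reactive phenols into neutral sulfate diesters that can be purified on silica, giving the target's 7,3',4'-tris(2,2,2-trichloroethyl) ester F9. Reductive fragmentation with Zn and HCO2NH4 in THF/MeOH at rt, followed by cold H+ exchange, then gives 17.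

**Further compounds**

F1 | step 4 | {[3,4-bis(benzyloxy)phenyl]ethynyl}trimethylsilane | C[Si](C)(C)C#Cc1ccc(OCc2ccccc2)c(OCc2ccccc2)c1
F2 | step 4 | 1,2-bis(benzyloxy)-4-ethynylbenzene | C#Cc1ccc(OCc2ccccc2)c(OCc2ccccc2)c1
F3 | step 4 | rac-1-[2,4-bis(benzyloxy)-6-hydroxyphenyl]-3-[3,4-bis(benzyloxy)phenyl]prop-2-yn-1-ol | OC(C#Cc1ccc(OCc2ccccc2)c(OCc2ccccc2)c1)c1c(O)cc(OCc2ccccc2)cc1OCc1ccccc1
F4 | step 4 | 1-[2,4-bis(benzyloxy)-6-hydroxyphenyl]-3-[3,4-bis(benzyloxy)phenyl]prop-2-yn-1-one | O=C(C#Cc1ccc(OCc2ccccc2)c(OCc2ccccc2)c1)c1c(O)cc(OCc2ccccc2)cc1OCc1ccccc1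
F5 | step 4 | 5,7,3',4'-tetra-O-benzylluteolin | O=c1cc(-c2ccc(OCc3ccccc3)c(OCc3ccccc3)c2)oc2cc(OCc3ccccc3)cc(OCc3ccccc3)c12
F6 | step 4 | rac-5,7,3',4'-tetra-O-benzylluteolin 2,3-oxide (cis-fused epoxide) | O=C1c2c(OCc3ccccc3)cc(OCc3ccccc3)cc2OC2(c3ccc(OCc4ccccc4)c(OCc4ccccc4)c3)OC12
F7 | step 5 | 7,3',4'-tri-O-benzylquercetin | O=c1c(O)c(-c2ccc(OCc3ccccc3)c(OCc3ccccc3)c2)oc2cc(OCc3ccccc3)cc(O)c12
F8 | step 5 | 3-O-acetyl-7,3',4'-tri-O-benzylquercetin | CC(=O)Oc1c(-c2ccc(OCc3ccccc3)c(OCc3ccccc3)c2)oc2cc(OCc3ccccc3)cc(O)c2c1=O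
F9 | step 8 | 7,3',4'-tris(2,2,2-trichloroethyl) ester of the target | CC(=O)Oc1c(-c2ccc(OS(=O)(=O)OCC(Cl)(Cl)Cl)c(OS(=O)(=O)OCC(Cl)(Cl)Cl)c2)oc2cc(OS(=O)(=O)OCC(Cl)(Cl)Cl)cc(O)c2c1=O
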